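The earlier runs and the new flask come from a simulation from invented constants; scatter was added.

- At each reading after the peak, take cL beside cD, because the choice at 40 h hangs on their difference.

| setting | maple | alder | flask |
|---|---|---|---|
| L | 0.18 M | 0.36 M | 0.18 M |
| Q | 0.108 M | 0.108 M | 0.108 M |
| temperature | 60 °C | 66 °C | 60 °C |
| remark | the very flask that is asked about, followed so far | run made earlier |  |
| time |  |  | 40 h |

maple run (percent of the L charged)

| time / h | D / % |
|---|---|
| 2.00 | 31.0 |
| 6.00 | 47.9 |
| 12.0 | 46.0 |
| 15.0 | 43.6 |
| 25.0 | 37.2 |

alder run (percent of the L charged)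

| time / min | D / % |
|---|---|
| 8.00 | 4.7 |
| 20.0 | 10.2 |
| 40.0 | 17.0 |
| 60.0 | 21.0 |
| 80.0 | 23.7 |

- a species is counted by the L in it: one Z counts as two
- removed D is counted in
- the earlier runs were read with a standard deviation of 0.3 percentage points
- steps that have been proposed: L + Q -> D; L + D -> Z
- additions bring no volume worth counting

- autumn: at 40 h take out 90% of the D then present, then wait 3.0 d
- winter: at 40 h add Q, 50.0% of the amount charged, then wait 3.0 d
- midnight: at 40 h raise the temperature by 15 K, then wait 3.0 d
- dusk: change nothing and wait 3.0 d more

- D, in percent of the L first charged, at 40 h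
- the remedy with the largest gain of D, or "none" below 2 percentage points (autumn / winter / midnight / dusk / none)
- D present, with what was taken out counted in, in percent of the L first charged, after autumn
- D present, with what was taken out counted in, in percent of the L first charged, after midnight

- Divide the rates of the proposed steps, L + Q -> D and L + D -> Z. At zero cQ, the second step takes one L per D, so time drops out and cD − cL stays constant.
- Find that constant by counting. Each Q used makes one D, and each D lost costs one more L, so cD − cL equals 2 × (Q used) − (L charged).
- Q is the limiting reagent in this flask, at 0.600 equivalents. Use up the charge and the difference becomes the floor, (2 cQ − cL)/cL on the charged amounts: 20.0%. D sinks toward it as cL sinks toward zero.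
- Take maple as being at zero cQ from 15.0 h on. Then (cD − floor)/cD falls exponentially, reading 0.541 at 15.0 h and 0.462 at 25.0 h.
- Extend that line. My reckoning gives D 31.5% at 40 h, with L 11.5%.
- Do not wait, and do not heat. Dusk and midnight keep the charges, so the floor stays and D slides toward it.
- Do not choose autumn. It banks 28.3%, and the total cannot rise without Q.
- Add Q. Winter's Q, 30.0% of the L charged, exceeds the L left in my reckoning. So the floor no longer applies, and D can gain up to that L.
- The forecast gives now 30.5%, g1 30%, g3 9%, and best autumn: “Autumn protects the removed D”. It parts from my choice, and its g3 stands below the floor.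
- The flask gives now 32.2%, best winter with 8.7 percentage points, g1 30.7%, and g3 20.4%.

    L + Q → D, rate k1*[L]*[Q]^0.5 (k = 0.766 M⁻⁰·⁵ h⁻¹, Ea = 62.0 kJ mol⁻¹)
    L + D → Z (k = 0.400 M⁻¹ h⁻¹, Ea = 67.0 kJ mol⁻¹)
    (constants at 60 °C)

- In this flask, D is made 8.68 times faster than it is used up at 1.69 h. But the half-life of D by L + D alone, at the charged concentrations, is 9.6 h, shorter than the 40 h waited, and with Q at 0% the flask holds D 32.2% and L 12.2% at 40.0 h, a difference of 20.0%.
- Try the neighbour kept at 75 °C. Its charges are the same, so the floor again gives cD − cL = 20.0% at zero cQ. Computed at 40.0 h, that neighbour holds Q 0%, D 23.0% and L 3.03%, a difference of 20.0%.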